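**Plan**

- Retrosynthesis first strips the four benzyl ethers, the C3 ester and the C1 methyl group, then opens ring A at C1–C2 and C1–C6. This releases C1 as carbon monoxide and leaves an open-chain tertiary 3-pivaloyloxy-1,4-enyne.
- The enabling feature is that ring A is a pentasubstituted benzene whose only CH (C2) lies between the oxygen-bearing carbons C1 (OMe) and C3 (OH). CO supplies C1, a terminal alkyne supplies C2 and C3 (the ester migrates onto C3), the carbinol carbon becomes C4 and an alkene becomes C5=C6. Because C4 and C6 carry the same 4-hydroxybenzyl group, only monomethylation has to be controlled, not which oxygen is methylated.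
- The enyne is cut at the alkyne–carbinol bond (ethynyl Grignard plus enone), the enone at C5=C6 (Horner–Wadsworth–Emmons), the ketophosphonate at its acyl bond, and the phosphonate chain at the ring B aryl–CH2 bond (B-alkyl Suzuki coupling).
- Forward: ring B is made as a diarylmethane bromide, extended to the phosphonate, acylated, olefinated, ethynylated and pivaloylated. Ring A is then closed around CO in one step, and methylation, ester cleavage and hydrogenolysis finish the synthesis.
- The target has no stereocentre. The only stereochemical element is the E geometry of the C5=C6 alkene, set in the olefination, which keeps H inside the closing triene. All racemic centres on the way are destroyed.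

Key step: step 10

Remark: ring A is numbered C1 (OMe), C2 (H), C3 (OH), C4 and C6 (4-hydroxybenzyl), C5 (ethylene bridge). Grignard reagent 3 (THF solution) and alcohol 12 are taken as purchased.

**Route**

Step 1
Reactants: 1 2-bromo-4-hydroxybenzaldehyde
Product: 2 4-(benzyloxy)-2-bromobenzaldehyde
Conditions: BnBr, K2CO3, DMF, rt
Reagents that add atoms: benzyl bromide, BrCc1ccccc1
Why: Williamson etherification of the phenoxide should give the benzyl ether that lasts until the final hydrogenolysis, the aldehyde and aryl bromide being inert.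

Step 2
Reactants: 2 4-(benzyloxy)-2-bromobenzaldehyde; 3 4-(benzyloxy)phenylmagnesium bromide
Product: 4 rac-[4-(benzyloxy)-2-bromophenyl][4-(benzyloxy)phenyl]methanol
Conditions: THF, −78 → 0 °C; then H2O
Reagents that add atoms: none
Why: Grignard 1,2-addition to the aldehyde at low temperature should outrun bromine–magnesium exchange at the aryl bromide and gives a racemic benzhydrol whose centre is removed in step 3.

Step 3
Reactants: 4 rac-[4-(benzyloxy)-2-bromophenyl][4-(benzyloxy)phenyl]methanol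
Product: 5 4-(benzyloxy)-1-[4-(benzyloxy)benzyl]-2-bromobenzene (ring B bromide)
Conditions: Et3SiH, CF3CO2H, CH2Cl2, 0 °C
Reagents that add atoms: none
Why: Ionic hydrogenation, in which the acid ionises the doubly para-alkoxy-stabilised benzhydrol and the silane delivers hydride, should leave the aryl bromide and benzyl ethers untouched at 0 °C.

Step 4
Reactants: 5 ring B bromide; 6 diethyl allylphosphonate
Product: 8 diethyl (3-{5-(benzyloxy)-2-[4-(benzyloxy)benzyl]phenyl}propyl)phosphonate, via alkylborane 7 (not isolated)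
Conditions: 6, 9-BBN, THF, 0 °C → rt; then 5, PdCl2(dppf) (5 mol %), K3PO4 (aq), DMF, 60 °C
Reagents that add atoms: none
Why: Anti-Markovnikov hydroboration of the terminal alkene followed by B-alkyl Suzuki–Miyaura coupling, in which zerovalent palladium inserts into the aryl bromide and the base-activated borane transfers its primary alkyl group, should tolerate the phosphonate ester.

Step 5
Reactants: 8 diethyl (3-arylpropyl)phosphonate; 9 4-(benzyloxy)phenylacetic acid
Product: 11 rac-diethyl (1-{5-(benzyloxy)-2-[4-(benzyloxy)benzyl]phenyl}-5-[4-(benzyloxy)phenyl]-4-oxopentan-3-yl)phosphonate, via acid chloride 10 (not isolated)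
Conditions: 9, (COCl)2, DMF (cat.), CH2Cl2, 0 °C → rt, evaporate; 8, n-BuLi, THF, −78 °C; CuI (copper iodide), −30 °C; then 10, −30 °C → rt
Reagents that add atoms: none
Why: The α-lithiated phosphonate is turned into its monovalent copper derivative, which undergoes the known acylation by acid chlorides without deprotonating the acidic arylacetyl CH2 or the product, so one equivalent of 8 should suffice; the new centre is racemic and vanishes in step 7.

Step 6
Reactants: 12 2-[4-(benzyloxy)phenyl]ethanol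
Product: 13 4-(benzyloxy)phenylacetaldehyde
Conditions: Dess–Martin periodinane, CH2Cl2, 0 °C → rt
Reagents that add atoms: none
Why: Dess–Martin oxidation should stop at the aldehyde under near-neutral conditions, and the enolisable arylacetaldehyde is used crude at once.

Step 7
Reactants: 11 β-ketophosphonate; 13 4-(benzyloxy)phenylacetaldehyde
Product: 14 (E)-1,5-bis[4-(benzyloxy)phenyl]-3-(2-{5-(benzyloxy)-2-[4-(benzyloxy)benzyl]phenyl}ethyl)pent-3-en-2-one
Conditions: Ba(OH)2 (activated), THF–H2O (40:1), 0 °C → rt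
Reagents that add atoms: none
Why: Horner–Wadsworth–Emmons olefination of an α-substituted β-ketophosphonate under mild Ba(OH)2 conditions should spare the enolisable aldehyde and the γ-benzylic enone and place the carbonyl group trans to the new CH2Ar group (E).

Step 8
Reactants: 14 (E)-enone; 15 ethynylmagnesium bromide
Product: 16 rac-(E)-3-[4-(benzyloxy)benzyl]-4-(2-{5-(benzyloxy)-2-[4-(benzyloxy)benzyl]phenyl}ethyl)-6-[4-(benzyloxy)phenyl]hex-4-en-1-yn-3-ol
Conditions: LaCl3·2LiCl, THF, −78 → 0 °C; then H2O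
Reagents that add atoms: none
Why: Grignard 1,2-addition of the acetylide to the enone carbonyl, with LaCl3·2LiCl raising carbonyl electrophilicity and suppressing enolisation at the benzylic CH2, should give the tertiary carbinol as a racemate whose centre becomes aromatic C4 in step 10.

Step 9
Reactants: 16 tertiary propargylic alcohol
Product: 17 rac-(E)-3-[4-(benzyloxy)benzyl]-4-(2-{5-(benzyloxy)-2-[4-(benzyloxy)benzyl]phenyl}ethyl)-6-[4-(benzyloxy)phenyl]hex-4-en-1-yn-3-yl pivalate
Conditions: LiN(SiMe3)2, THF, −78 °C; then t-BuCOCl, DMAP (cat.), −78 °C → rt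
Reagents that add atoms: pivaloyl chloride, CC(C)(C)C(Cl)=O
Why: O-Acylation of the preformed lithium alkoxide (the OH is far more acidic than the alkyne CH) is the usual way to esterify a hindered tertiary propargylic alcohol without ionising its allylic and propargylic C–O bond.

Step 10
Reactants: 17 tertiary 3-pivaloyloxy-1,4-enyne; 18 carbon monoxide
Product: 21 2,4-bis[4-(benzyloxy)benzyl]-3-(2-{5-(benzyloxy)-2-[4-(benzyloxy)benzyl]phenyl}ethyl)-5-hydroxyphenyl pivalate, via dienylketene 19 (not isolated), via cyclohexadienone 20 (not isolated)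
Conditions: [RhCl(CO)2]2 (5 mol %), CO (50 atm), CH2Cl2, 80 °C, autoclave
Reagents that add atoms: none
Why: Monovalent rhodium activates the terminal alkyne, the pivalate carbonyl oxygen attacks the internal alkyne carbon and the ester shifts from the carbinol carbon (future C4) to that carbon (future C3), leaving a rhodium dienylcarbene at the former alkyne terminus (C2). CO inserts into the carbene to give dienylketene 19, whose ketene carbon (C1) bonds to the alkene terminus (C6) in a thermal disrotatory 6π electrocyclisation, the only ring closure, and enolisation of the resulting dienone 20 aromatises ring A. The closest known reaction is the [RhCl(CO)2]2-catalysed [5+1] cycloaddition of 3-acyloxy-1,4-enynes with CO to resorcinol monoesters. No stereocentre is formed and the racemic carbinol centre of 17 is erased. The step needs 1,2- rather than 1,3-acyloxy migration, which the terminal alkyne favours, and CO capture ahead of Rautenstrauch-type five-ring closure, which CO pressure favours, while the E alkene puts H and not CH2Ar inside the closing triene. The two ring oxygens emerge differentiated as the free C1 phenol and the C3 pivalate, which is all that is required because C4 and C6 bear identical groups.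

Step 11
Reactants: 21 ring A phenol pivalate
Product: 22 2,4-bis[4-(benzyloxy)benzyl]-3-(2-{5-(benzyloxy)-2-[4-(benzyloxy)benzyl]phenyl}ethyl)-5-methoxyphenyl pivalate
Conditions: MeI, K2CO3, acetone, 40 °C
Reagents that add atoms: iodomethane, CI
Why: Williamson methylation of the only free phenol should methylate exactly one oxygen, because the hindered aryl pivalate neither cleaves nor transfers under carbonate in acetone.

Step 12
Reactants: 22 methyl ether pivalate
Product: 23 2,4-bis[4-(benzyloxy)benzyl]-3-(2-{5-(benzyloxy)-2-[4-(benzyloxy)benzyl]phenyl}ethyl)-5-methoxyphenol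
Conditions: NaOMe, MeOH–THF, 50 °C; then 1 M HCl
Reagents that add atoms: none
Why: Methanolysis of the aryl pivalate by methoxide should release the phenoxide, a good leaving group, while benzyl and methyl ethers are inert.

Step 13
Reactants: 23 tetrabenzyl ether of the target
Product: 24 3-{2-[5-hydroxy-2-(4-hydroxybenzyl)phenyl]ethyl}-2,4-bis(4-hydroxybenzyl)-5-methoxyphenol (CNP0147493.0)
Conditions: H2 (1 atm), 10% Pd/C, EtOAc–MeOH, rt
Reagents that add atoms: none
Why: Palladium-catalysed hydrogenolysis should cleave the four O-benzyl bonds, while the diarylmethane C–C bonds and the aryl methyl ether are stable.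

**Compound list**

1 | 2-bromo-4-hydroxybenzaldehyde | O=Cc1ccc(O)cc1Br | starting material
2 | 4-(benzyloxy)-2-bromobenzaldehyde | O=Cc1ccc(OCc2ccccc2)cc1Br | intermediate
3 | 4-(benzyloxy)phenylmagnesium bromide | Br[Mg]c1ccc(OCc2ccccc2)cc1 | starting material
4 | rac-[4-(benzyloxy)-2-bromophenyl][4-(benzyloxy)phenyl]methanol | OC(c1ccc(OCc2ccccc2)cc1)c1ccc(OCc2ccccc2)cc1Br | intermediate
5 | 4-(benzyloxy)-1-[4-(benzyloxy)benzyl]-2-bromobenzene | Brc1cc(OCc2ccccc2)ccc1Cc1ccc(OCc2ccccc2)cc1 | intermediate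
6 | diethyl allylphosphonate | C=CCP(=O)(OCC)OCC | starting material
7 | diethyl [3-(9-borabicyclo[3.3.1]nonan-9-yl)propyl]phosphonate | CCOP(=O)(OCC)CCCB1C2CCCC1CCC2 | intermediate (not isolated)
8 | diethyl (3-{5-(benzyloxy)-2-[4-(benzyloxy)benzyl]phenyl}propyl)phosphonate | CCOP(=O)(OCC)CCCc1cc(OCc2ccccc2)ccc1Cc1ccc(OCc2ccccc2)cc1 | intermediate
9 | 4-(benzyloxy)phenylacetic acid | O=C(O)Cc1ccc(OCc2ccccc2)cc1 | starting material
10 | 4-(benzyloxy)phenylacetyl chloride | O=C(Cl)Cc1ccc(OCc2ccccc2)cc1 | intermediate (not isolated)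
11 | rac-diethyl (1-{5-(benzyloxy)-2-[4-(benzyloxy)benzyl]phenyl}-5-[4-(benzyloxy)phenyl]-4-oxopentan-3-yl)phosphonate | CCOP(=O)(OCC)C(CCc1cc(OCc2ccccc2)ccc1Cc1ccc(OCc2ccccc2)cc1)C(=O)Cc1ccc(OCc2ccccc2)cc1 | intermediate
12 | 2-[4-(benzyloxy)phenyl]ethanol | OCCc1ccc(OCc2ccccc2)cc1 | starting material
13 | 4-(benzyloxy)phenylacetaldehyde | O=CCc1ccc(OCc2ccccc2)cc1 | intermediate
14 | (E)-1,5-bis[4-(benzyloxy)phenyl]-3-(2-{5-(benzyloxy)-2-[4-(benzyloxy)benzyl]phenyl}ethyl)pent-3-en-2-one | O=C(Cc1ccc(OCc2ccccc2)cc1)/C(CCc1cc(OCc2ccccc2)ccc1Cc1ccc(OCc2ccccc2)cc1)=C/Cc1ccc(OCc2ccccc2)cc1 | intermediate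
15 | ethynylmagnesium bromide | C#C[Mg]Br | starting material
16 | rac-(E)-3-[4-(benzyloxy)benzyl]-4-(2-{5-(benzyloxy)-2-[4-(benzyloxy)benzyl]phenyl}ethyl)-6-[4-(benzyloxy)phenyl]hex-4-en-1-yn-3-ol | C#CC(O)(Cc1ccc(OCc2ccccc2)cc1)/C(CCc1cc(OCc2ccccc2)ccc1Cc1ccc(OCc2ccccc2)cc1)=C/Cc1ccc(OCc2ccccc2)cc1 | intermediate
17 | rac-(E)-3-[4-(benzyloxy)benzyl]-4-(2-{5-(benzyloxy)-2-[4-(benzyloxy)benzyl]phenyl}ethyl)-6-[4-(benzyloxy)phenyl]hex-4-en-1-yn-3-yl pivalate | C#CC(OC(=O)C(C)(C)C)(Cc1ccc(OCc2ccccc2)cc1)/C(CCc1cc(OCc2ccccc2)ccc1Cc1ccc(OCc2ccccc2)cc1)=C/Cc1ccc(OCc2ccccc2)cc1 | intermediate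
18 | carbon monoxide | [C-]#[O+] | starting material
19 | dienylketene with pivaloyloxy on C3 (C2 and C5 cis about C3=C4; C4 and the benzylic CH2 trans about C5=C6) | O=C=C/C(OC(=O)C(C)(C)C)=C(Cc1ccc(OCc2ccccc2)cc1)\C(CCc1cc(OCc2ccccc2)ccc1Cc1ccc(OCc2ccccc2)cc1)=C\Cc1ccc(OCc2ccccc2)cc1 | intermediate (not isolated)
20 | rac-cyclohexa-2,4-dien-1-one tautomer of 21 (sp3 C6 bearing H and the benzyl group) | O=C1C=C(OC(=O)C(C)(C)C)C(Cc2ccc(OCc3ccccc3)cc2)=C(CCc2cc(OCc3ccccc3)ccc2Cc2ccc(OCc3ccccc3)cc2)C1Cc1ccc(OCc2ccccc2)cc1 | intermediate (not isolated)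
21 | 2,4-bis[4-(benzyloxy)benzyl]-3-(2-{5-(benzyloxy)-2-[4-(benzyloxy)benzyl]phenyl}ethyl)-5-hydroxyphenyl pivalate | CC(C)(C)C(=O)Oc1cc(O)c(Cc2ccc(OCc3ccccc3)cc2)c(CCc2cc(OCc3ccccc3)ccc2Cc2ccc(OCc3ccccc3)cc2)c1Cc1ccc(OCc2ccccc2)cc1 | intermediate
22 | 2,4-bis[4-(benzyloxy)benzyl]-3-(2-{5-(benzyloxy)-2-[4-(benzyloxy)benzyl]phenyl}ethyl)-5-methoxyphenyl pivalate | COc1cc(OC(=O)C(C)(C)C)c(Cc2ccc(OCc3ccccc3)cc2)c(CCc2cc(OCc3ccccc3)ccc2Cc2ccc(OCc3ccccc3)cc2)c1Cc1ccc(OCc2ccccc2)cc1 | intermediate
23 | 2,4-bis[4-(benzyloxy)benzyl]-3-(2-{5-(benzyloxy)-2-[4-(benzyloxy)benzyl]phenyl}ethyl)-5-methoxyphenol | COc1cc(O)c(Cc2ccc(OCc3ccccc3)cc2)c(CCc2cc(OCc3ccccc3)ccc2Cc2ccc(OCc3ccccc3)cc2)c1Cc1ccc(OCc2ccccc2)cc1 | intermediate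
24 | 3-{2-[5-hydroxy-2-(4-hydroxybenzyl)phenyl]ethyl}-2,4-bis(4-hydroxybenzyl)-5-methoxyphenol (CNP0147493.0) | COc1cc(O)c(Cc2ccc(O)cc2)c(CCc2cc(O)ccc2Cc2ccc(O)cc2)c1Cc1ccc(O)cc1 | target

**Count and risks**

Total step count: 13. Longest linear sequence: 12 steps (steps 1–5 and 7–13 from 1; step 6 is a one-step side branch).

Most likely to fail, in order:

1. Step 10. Crowding around the tetrasubstituted enol ester may slow CO uptake, so that the rhodium carbene is diverted into five-membered ring closure or the ester shifts 1,3 to an allenyl ester. The fallback is a Danheiser benzannulation in its photochemical Wolff form; it sets out from 8 and returns at 23. Commercial 3-[4-(benzyloxy)phenyl]propanoic acid is converted with (COCl)2 into 3-[4-(benzyloxy)phenyl]propanoyl chloride F1. F1 acylates the monovalent copper derivative of 8 as in step 5 to give the homologous ketophosphonate F2. Olefination of F2 with 13 as in step 7 gives the (E)-enone F3. Trifluoroacetylation of the kinetic lithium enolate of F3 (LiN(SiMe3)2, CF3CO2CH2CF3, −78 °C) gives the trifluoroacetyl diketone F4. Diazo transfer to F4 with methanesulfonyl azide, Et3N and water in MeCN gives the diazo ketone F5. Irradiation of F5 in the presence of methoxyacetylene F6 (freshly made from chloroacetaldehyde dimethyl acetal and NaNH2) should give, by Wolff rearrangement, the vinylketene F7. F7 is trapped by F6 in the known [2+2] cycloaddition, four-electron ring opening and 6π closure cascade, completed by warming to 80 °C. This delivers 23 directly, with OH from the ketene carbon and OMe from the alkyne, so steps 11 and 12 are not needed.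

2. Step 7. The base may move the new double bond into conjugation with the aryl ring, the arylacetaldehyde may self-condense, and the alkene geometry may erode. The fallback builds the alkene by cross-metathesis; it sets out from 11 and returns at 14. Olefination of 11 with aqueous formaldehyde and K2CO3 in THF at rt should give the α-methylene ketone F8. Cross-metathesis of F8 with 1-allyl-4-(benzyloxy)benzene F9 (from Grignard reagent 3 and allyl bromide, THF, 0 °C) under the second-generation Hoveyda–Grubbs catalyst in CH2Cl2 at 40 °C should give 14. The conditions are neutral and the E-trisubstituted enone is the thermodynamic product.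

3. Step 9. The crowded tertiary alkoxide may fail to be acylated by the bulky acid chloride, or may fragment by loss of acetylide on warming. The fallback uses the smaller acetate as migrating group; it sets out from 16 and returns at 23. LiN(SiMe3)2 then Ac2O in THF at −78 °C → 0 °C should give the enyne acetate F10. Carbonylation of F10 under the conditions of step 10 should give the ring A phenol acetate F11. Mitsunobu methylation of F11 (MeOH, PPh3, diisopropyl azodicarboxylate, THF, rt) is neutral, avoids acetyl transfer between phenols, and gives the methyl ether acetate F12. Methanolysis of F12 with K2CO3 in MeOH at rt gives 23.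

**Further compounds**

F1 | step 10 | 3-[4-(benzyloxy)phenyl]propanoyl chloride | O=C(Cl)CCc1ccc(OCc2ccccc2)cc1
F2 | step 10 | rac-diethyl (1-{5-(benzyloxy)-2-[4-(benzyloxy)benzyl]phenyl}-6-[4-(benzyloxy)phenyl]-4-oxohexan-3-yl)phosphonate | CCOP(=O)(OCC)C(CCc1cc(OCc2ccccc2)ccc1Cc1ccc(OCc2ccccc2)cc1)C(=O)CCc1ccc(OCc2ccccc2)cc1
F3 | step 10 | (E)-1,6-bis[4-(benzyloxy)phenyl]-4-(2-{5-(benzyloxy)-2-[4-(benzyloxy)benzyl]phenyl}ethyl)hex-4-en-3-one | O=C(CCc1ccc(OCc2ccccc2)cc1)/C(CCc1cc(OCc2ccccc2)ccc1Cc1ccc(OCc2ccccc2)cc1)=C/Cc1ccc(OCc2ccccc2)cc1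
F4 | step 10 | rac-(E)-3-[4-(benzyloxy)benzyl]-1,1,1-trifluoro-5-(2-{5-(benzyloxy)-2-[4-(benzyloxy)benzyl]phenyl}ethyl)-7-[4-(benzyloxy)phenyl]hept-5-ene-2,4-dione | O=C(C(Cc1ccc(OCc2ccccc2)cc1)C(=O)C(F)(F)F)/C(CCc1cc(OCc2ccccc2)ccc1Cc1ccc(OCc2ccccc2)cc1)=C/Cc1ccc(OCc2ccccc2)cc1
F5 | step 10 | (E)-2-diazo-1,6-bis[4-(benzyloxy)phenyl]-4-(2-{5-(benzyloxy)-2-[4-(benzyloxy)benzyl]phenyl}ethyl)hex-4-en-3-one | O=C(C(=[N+]=[N-])Cc1ccc(OCc2ccccc2)cc1)/C(CCc1cc(OCc2ccccc2)ccc1Cc1ccc(OCc2ccccc2)cc1)=C/Cc1ccc(OCc2ccccc2)cc1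
F6 | step 10 | methoxyacetylene | COC#C
F7 | step 10 | vinylketene (ketene carbon trans to the benzylic CH2 about the alkene) | O=C=C(Cc1ccc(OCc2ccccc2)cc1)/C(CCc1cc(OCc2ccccc2)ccc1Cc1ccc(OCc2ccccc2)cc1)=C/Cc1ccc(OCc2ccccc2)cc1
F8 | step 7 | 1-[4-(benzyloxy)phenyl]-5-{5-(benzyloxy)-2-[4-(benzyloxy)benzyl]phenyl}-3-methylidenepentan-2-one | C=C(CCc1cc(OCc2ccccc2)ccc1Cc1ccc(OCc2ccccc2)cc1)C(=O)Cc1ccc(OCc2ccccc2)cc1
F9 | step 7 | 1-allyl-4-(benzyloxy)benzene | C=CCc1ccc(OCc2ccccc2)cc1
F10 | step 9 | rac-(E)-3-[4-(benzyloxy)benzyl]-4-(2-{5-(benzyloxy)-2-[4-(benzyloxy)benzyl]phenyl}ethyl)-6-[4-(benzyloxy)phenyl]hex-4-en-1-yn-3-yl acetate | C#CC(OC(C)=O)(Cc1ccc(OCc2ccccc2)cc1)/C(CCc1cc(OCc2ccccc2)ccc1Cc1ccc(OCc2ccccc2)cc1)=C/Cc1ccc(OCc2ccccc2)cc1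
F11 | step 9 | 2,4-bis[4-(benzyloxy)benzyl]-3-(2-{5-(benzyloxy)-2-[4-(benzyloxy)benzyl]phenyl}ethyl)-5-hydroxyphenyl acetate | CC(=O)Oc1cc(O)c(Cc2ccc(OCc3ccccc3)cc2)c(CCc2cc(OCc3ccccc3)ccc2Cc2ccc(OCc3ccccc3)cc2)c1Cc1ccc(OCc2ccccc2)cc1
F12 | step 9 | 2,4-bis[4-(benzyloxy)benzyl]-3-(2-{5-(benzyloxy)-2-[4-(benzyloxy)benzyl]phenyl}ethyl)-5-methoxyphenyl acetate | COc1cc(OC(C)=O)c(Cc2ccc(OCc3ccccc3)cc2)c(CCc2cc(OCc3ccccc3)ccc2Cc2ccc(OCc3ccccc3)cc2)c1Cc1ccc(OCc2ccccc2)cc1
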